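**Plan**
- Retrosynthesis: the six benzyl ethers are cut first. Ring C of the flavanone half is then opened at O1–C8a and C4–C4a together, giving an aryne on ring A and an (S)-β-hydroxy ester. The 8,8''-biaryl bond is cut next, and last the pyranone ring of the flavone half.
- Enabling feature: in ring A of the flavanone half, C8a and C4a are neighbouring carbons that carry O1 and the C4 carbonyl, and the C5 oxygen sits next to C4a. An aryne across C8a/C4a, polarised by that C5 oxygen, can take up the alkoxide oxygen at C8a and the acyl carbon at C4a in one operation.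
- Forward order: flavone ring (chalcone, then oxidative cyclisation) → biaryl by Negishi coupling onto a doubly ortho-metalated phloroglucinol carbamate → silyl triflate → aryne annulation that forms O1–C8a and closes ring C through C4–C4a → hydrogenolysis.
- Stereochemistry: C2 (S) is set by Noyori asymmetric transfer hydrogenation of a β-keto ester. Its C–O bond is never broken afterwards, and the flavanone sees only fluoride at low temperature and neutral hydrogenolysis.

Key step: step 10

Assumption: the SMILES defines only C2, so the tetra-ortho-oxygenated 8,8''-biaryl axis is left uncontrolled and the route fixes the (2S) centre only.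

**Route**

Step 1
Reactants: 1 1-[2,4-bis(benzyloxy)-6-hydroxyphenyl]ethan-1-one
Product: 2 1-[4,6-bis(benzyloxy)-2-hydroxy-3-iodophenyl]ethan-1-one
Conditions: NIS (1.0 equiv), TFA (cat.), MeCN, 0 °C to rt
Reagents that add atoms: N-iodosuccinimide, O=C1CCC(=O)N1I
Why: Electrophilic aromatic iodination of a phloroglucinol ring; the position between the chelated OH and one OBn should react in preference to the position buttressed by two benzyloxy groups.

Step 2
Reactants: 2 1-[4,6-bis(benzyloxy)-2-hydroxy-3-iodophenyl]ethan-1-one; 3 4-(benzyloxy)benzaldehyde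
Product: 4 (E)-1-[4,6-bis(benzyloxy)-2-hydroxy-3-iodophenyl]-3-[4-(benzyloxy)phenyl]prop-2-en-1-one
Conditions: KOH, EtOH–THF, rt; then aq. HCl
Reagents that add atoms: none
Why: Claisen–Schmidt condensation of a 2'-hydroxyacetophenone with a non-enolisable aldehyde should give the (E)-chalcone; aryl iodide and benzyl ethers are inert to aqueous alkali.

Step 3
Reactants: 4 (E)-1-[4,6-bis(benzyloxy)-2-hydroxy-3-iodophenyl]-3-[4-(benzyloxy)phenyl]prop-2-en-1-one
Product: 5 5,7-bis(benzyloxy)-2-[4-(benzyloxy)phenyl]-8-iodo-4H-chromen-4-one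
Conditions: I2 (10 mol%), DMSO, 130 °C
Reagents that add atoms: none
Why: Iodine/DMSO oxidative cyclisation of a 2'-hydroxychalcone (oxa-Michael closure, then dehydrogenation with DMSO as terminal oxidant) should give the flavone with the iodine fixed at C8 by the substitution pattern of 2.

Step 4
Reactants: 6 3,5-bis(benzyloxy)phenol
Product: 7 3,5-bis(benzyloxy)phenyl N-(propan-2-yl)carbamate
Conditions: i-PrNCO, Et3N (cat.), CH2Cl2, rt
Reagents that add atoms: isopropyl isocyanate, CC(C)N=C=O
Why: Base-catalysed addition of a phenol to an isocyanate installs a directing group for ortho-metalation that can later be removed under mild E1cB conditions.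

Step 5
Reactants: 7 3,5-bis(benzyloxy)phenyl N-(propan-2-yl)carbamate
Product: 11 3,5-bis(benzyloxy)-2-(trimethylsilyl)phenyl N-(propan-2-yl)carbamate, via N-TMS carbamate 8 (not isolated), via aryllithium 9 (not isolated), via N-TMS C-TMS carbamate 10 (not isolated)
Conditions: TMSOTf, TMEDA, Et2O, 0 °C to rt; n-BuLi (2.2 equiv), TMEDA, −78 °C; TMSCl, −78 °C to rt; aq. NH4Cl
Reagents that add atoms: chlorotrimethylsilane, C[Si](C)(C)Cl
Why: Directed ortho-metalation of an N-monoalkyl carbamate whose N–H is masked in the flask by silylation should lithiate the position flanked by carbamate and benzyloxy oxygen, the two such positions being equivalent by symmetry; −78 °C keeps benzylic deprotonation and anionic Fries migration slow, and the labile N–Si bond is hydrolysed on work-up.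

Step 6
Reactants: 11 3,5-bis(benzyloxy)-2-(trimethylsilyl)phenyl N-(propan-2-yl)carbamate; 5 5,7-bis(benzyloxy)-2-[4-(benzyloxy)phenyl]-8-iodo-4H-chromen-4-one
Product: 16 3,5-bis(benzyloxy)-2-{5,7-bis(benzyloxy)-2-[4-(benzyloxy)phenyl]-4-oxo-4H-chromen-8-yl}-6-(trimethylsilyl)phenyl N-(propan-2-yl)carbamate, via N-TBS carbamate 12 (not isolated), via aryllithium 13 (not isolated), via arylzinc chloride 14 (not isolated), via N-TBS biaryl carbamate 15 (not isolated)
Conditions: TBSOTf, TMEDA, Et2O, 0 °C to rt; n-BuLi (2.2 equiv), TMEDA, −78 °C; ZnCl2, THF, −78 °C to rt; then 5, Pd2(dba)3 (2.5 mol%), RuPhos (10 mol%), THF–NMP, 70 °C; aq. NaHSO4 work-up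
Reagents that add atoms: none
Why: Directed ortho-metalation at the one remaining position ortho to the carbamate, with the N–H now masked as the more robust tert-butyldimethylsilyl derivative so that the mask survives warming with ZnCl2 and the 70 °C coupling and is removed only by the acidic work-up; transmetalation to zinc at −78 °C gives a nucleophile that tolerates the chromone carbonyl and cannot undergo anionic Fries migration, and Negishi coupling with a bulky dialkylbiarylphosphine is an established way to tetra-ortho-substituted biaryls.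

Step 7
Reactants: 16 3,5-bis(benzyloxy)-2-{5,7-bis(benzyloxy)-2-[4-(benzyloxy)phenyl]-4-oxo-4H-chromen-8-yl}-6-(trimethylsilyl)phenyl N-(propan-2-yl)carbamate
Product: 18 3,5-bis(benzyloxy)-2-{5,7-bis(benzyloxy)-2-[4-(benzyloxy)phenyl]-4-oxo-4H-chromen-8-yl}-6-(trimethylsilyl)phenyl trifluoromethanesulfonate, via silyl phenol 17 (not isolated)
Conditions: DBU, Et2NH, MeCN, 40 °C; then PhNTf2, rt
Reagents that add atoms: N-phenylbis(trifluoromethanesulfonimide), O=S(=O)(N(c1ccccc1)S(=O)(=O)C(F)(F)F)C(F)(F)F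
Why: E1cB cleavage of the N–H carbamate (isocyanate trapped by Et2NH) followed by triflation of the phenoxide in the same flask is the standard entry to 2-silylaryl triflates; the flavone, benzyl ethers and the aryl–silicon bond are stable to amine bases.

Step 8
Reactants: 19 1-[4-(benzyloxy)phenyl]ethan-1-one
Product: 20 methyl 3-[4-(benzyloxy)phenyl]-3-oxopropanoate
Conditions: NaH, (MeO)2CO, THF, reflux; AcOH quench
Reagents that add atoms: dimethyl carbonate, COC(=O)OC
Why: Crossed Claisen condensation of a methyl ketone enolate with dimethyl carbonate, driven by formation of the β-keto ester enolate.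

Step 9
Reactants: 20 methyl 3-[4-(benzyloxy)phenyl]-3-oxopropanoate
Product: 21 methyl (3S)-3-[4-(benzyloxy)phenyl]-3-hydroxypropanoate
Conditions: RuCl(p-cymene)[(S,S)-TsDPEN] (1 mol%), HCO2H–Et3N (5:2), EtOAc, 40 °C
Reagents that add atoms: none
Why: Noyori asymmetric transfer hydrogenation of an aryl ketone; the (S,S)-TsDPEN catalyst should deliver hydride to the face that gives the (S)-carbinol, as it does for acetophenone (aryl/alkyl differentiation by the CH/π contact with the arene ligand), and the benzyl ether is not touched by this homogeneous catalyst.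

Step 10
Reactants: 18 3,5-bis(benzyloxy)-2-{5,7-bis(benzyloxy)-2-[4-(benzyloxy)phenyl]-4-oxo-4H-chromen-8-yl}-6-(trimethylsilyl)phenyl trifluoromethanesulfonate; 21 methyl (3S)-3-[4-(benzyloxy)phenyl]-3-hydroxypropanoate
Product: 24 (2S)-5,7-bis(benzyloxy)-2-[4-(benzyloxy)phenyl]-8-{5,7-bis(benzyloxy)-2-[4-(benzyloxy)phenyl]-4-oxo-4H-chromen-8-yl}-2,3-dihydro-4H-chromen-4-one, via aryne 22 (not isolated), via arylpotassium 23 (not isolated)
Conditions: KF, 18-crown-6, 21 (2 equiv), 4 Å MS, THF, −20 °C to rt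
Reagents that add atoms: none
Why: Proposed new method: fluoride attacks silicon of 18 and triflate leaves to give aryne 22, whose triple bond lies between C8a and C4a of the future ring A; the fluoride-activated secondary alkoxide of 21 adds to C8a, and the aryl anion 23 formed at C4a attacks the methyl ester through a six-membered transition state and expels methoxide, so that O1–C8a forms first and ring C is closed by the C4–C4a bond (6-exo-trig acyl substitution). The closest known reaction types are the fluoride-induced annulation of arynes with methyl salicylates to xanthones (aryl ether formation, then intramolecular acylation of the aryl anion) and the O–H insertion of aliphatic alcohols into arynes; new here are the β-hydroxy ester as partner and the hindered biaryl aryne. No stereocentre is created: C2 comes from 21 with retention because its C–O bond is never broken, which avoids any substitution at the ionisable 4-alkoxybenzylic carbon. Regioselectivity rests on the groups beside the triple bond: the benzyloxy group on C5, next to C4a, is σ-withdrawing and distorts the aryne so that C8a is the more electrophilic terminus and the developing carbanion at C4a is stabilised beside the C–O bond, while the flavonyl group on C8, next to C8a, is electronically weak and twisted out of plane and adds only steric demand. Chemoselectivity (acylation of 23 faster than its protonation, no attack of the 7''-benzyloxy oxygen on the aryne) should be secured by the six-membered intramolecular trap in aprotic THF at low temperature and by the strain of the 1,9-disubstituted dibenzofuran-type oxonium that the competing closure would require. The medium is free of acid and only weakly basic, which both the acid-labile benzylic aryl ether stage and the base-sensitive flavanone need.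

Step 11
Reactants: 24 (2S)-5,7-bis(benzyloxy)-2-[4-(benzyloxy)phenyl]-8-{5,7-bis(benzyloxy)-2-[4-(benzyloxy)phenyl]-4-oxo-4H-chromen-8-yl}-2,3-dihydro-4H-chromen-4-one
Product: 25 (2S)-5,7-dihydroxy-8-[5,7-dihydroxy-2-(4-hydroxyphenyl)-4-oxo-4H-chromen-8-yl]-2-(4-hydroxyphenyl)-2,3-dihydro-4H-chromen-4-one
Conditions: H2 (1 atm), Pd/C (10%), THF–MeOH, rt
Reagents that add atoms: none
Why: Hydrogenolysis of six aryl benzyl ethers under neutral conditions should leave C2 untouched; the chromone double bond, the aryl ketone and the cyclic benzylic C2–O1 bond are reduced much more slowly than O-benzyl groups, so the reaction is stopped at full debenzylation.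

**Compound list**
1 | 1-[2,4-bis(benzyloxy)-6-hydroxyphenyl]ethan-1-one | CC(=O)c1c(O)cc(OCc2ccccc2)cc1OCc1ccccc1 | starting material
2 | 1-[4,6-bis(benzyloxy)-2-hydroxy-3-iodophenyl]ethan-1-one | CC(=O)c1c(O)c(I)c(OCc2ccccc2)cc1OCc1ccccc1 | intermediate
3 | 4-(benzyloxy)benzaldehyde | O=Cc1ccc(OCc2ccccc2)cc1 | starting material
4 | (E)-1-[4,6-bis(benzyloxy)-2-hydroxy-3-iodophenyl]-3-[4-(benzyloxy)phenyl]prop-2-en-1-one | O=C(/C=C/c1ccc(OCc2ccccc2)cc1)c1c(O)c(I)c(OCc2ccccc2)cc1OCc1ccccc1 | intermediate
5 | 5,7-bis(benzyloxy)-2-[4-(benzyloxy)phenyl]-8-iodo-4H-chromen-4-one | O=c1cc(-c2ccc(OCc3ccccc3)cc2)oc2c(I)c(OCc3ccccc3)cc(OCc3ccccc3)c12 | intermediate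
6 | 3,5-bis(benzyloxy)phenol | Oc1cc(OCc2ccccc2)cc(OCc2ccccc2)c1 | starting material
7 | 3,5-bis(benzyloxy)phenyl N-(propan-2-yl)carbamate | CC(C)NC(=O)Oc1cc(OCc2ccccc2)cc(OCc2ccccc2)c1 | intermediate
8 | 3,5-bis(benzyloxy)phenyl N-(propan-2-yl)-N-(trimethylsilyl)carbamate | CC(C)N([Si](C)(C)C)C(=O)Oc1cc(OCc2ccccc2)cc(OCc2ccccc2)c1 | intermediate
9 | 2-lithio derivative of 8 (lithium ortho to the carbamate oxygen) | CC(C)N([Si](C)(C)C)C(=O)Oc1cc(OCc2ccccc2)cc(OCc2ccccc2)c1[Li] | intermediate
10 | 3,5-bis(benzyloxy)-2-(trimethylsilyl)phenyl N-(propan-2-yl)-N-(trimethylsilyl)carbamate | CC(C)N([Si](C)(C)C)C(=O)Oc1cc(OCc2ccccc2)cc(OCc2ccccc2)c1[Si](C)(C)C | intermediate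
11 | 3,5-bis(benzyloxy)-2-(trimethylsilyl)phenyl N-(propan-2-yl)carbamate | CC(C)NC(=O)Oc1cc(OCc2ccccc2)cc(OCc2ccccc2)c1[Si](C)(C)C | intermediate
12 | 3,5-bis(benzyloxy)-2-(trimethylsilyl)phenyl N-[tert-butyl(dimethyl)silyl]-N-(propan-2-yl)carbamate | CC(C)N([Si](C)(C)C(C)(C)C)C(=O)Oc1cc(OCc2ccccc2)cc(OCc2ccccc2)c1[Si](C)(C)C | intermediate
13 | 6-lithio derivative of 12 | CC(C)N([Si](C)(C)C(C)(C)C)C(=O)Oc1c([Li])c(OCc2ccccc2)cc(OCc2ccccc2)c1[Si](C)(C)C | intermediate
14 | 6-(chlorozincio) derivative of 12 | CC(C)N([Si](C)(C)C(C)(C)C)C(=O)Oc1c([Zn]Cl)c(OCc2ccccc2)cc(OCc2ccccc2)c1[Si](C)(C)C | intermediate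
15 | N-[tert-butyl(dimethyl)silyl] derivative of biaryl carbamate 16 | CC(C)N([Si](C)(C)C(C)(C)C)C(=O)Oc1c(-c2c(OCc3ccccc3)cc(OCc3ccccc3)c3c(=O)cc(-c4ccc(OCc5ccccc5)cc4)oc23)c(OCc2ccccc2)cc(OCc2ccccc2)c1[Si](C)(C)C | intermediate
16 | 3,5-bis(benzyloxy)-2-{5,7-bis(benzyloxy)-2-[4-(benzyloxy)phenyl]-4-oxo-4H-chromen-8-yl}-6-(trimethylsilyl)phenyl N-(propan-2-yl)carbamate | CC(C)NC(=O)Oc1c(-c2c(OCc3ccccc3)cc(OCc3ccccc3)c3c(=O)cc(-c4ccc(OCc5ccccc5)cc4)oc23)c(OCc2ccccc2)cc(OCc2ccccc2)c1[Si](C)(C)C | intermediate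
17 | 5,7-bis(benzyloxy)-2-[4-(benzyloxy)phenyl]-8-[4,6-bis(benzyloxy)-2-hydroxy-3-(trimethylsilyl)phenyl]-4H-chromen-4-one | Oc1c(-c2c(OCc3ccccc3)cc(OCc3ccccc3)c3c(=O)cc(-c4ccc(OCc5ccccc5)cc4)oc23)c(OCc2ccccc2)cc(OCc2ccccc2)c1[Si](C)(C)C | intermediate
18 | 3,5-bis(benzyloxy)-2-{5,7-bis(benzyloxy)-2-[4-(benzyloxy)phenyl]-4-oxo-4H-chromen-8-yl}-6-(trimethylsilyl)phenyl trifluoromethanesulfonate | O=S(=O)(Oc1c(-c2c(OCc3ccccc3)cc(OCc3ccccc3)c3c(=O)cc(-c4ccc(OCc5ccccc5)cc4)oc23)c(OCc2ccccc2)cc(OCc2ccccc2)c1[Si](C)(C)C)C(F)(F)F | intermediate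
19 | 1-[4-(benzyloxy)phenyl]ethan-1-one | CC(=O)c1ccc(OCc2ccccc2)cc1 | starting material
20 | methyl 3-[4-(benzyloxy)phenyl]-3-oxopropanoate | COC(=O)CC(=O)c1ccc(OCc2ccccc2)cc1 | intermediate
21 | methyl (3S)-3-[4-(benzyloxy)phenyl]-3-hydroxypropanoate | COC(=O)C[C@@H](c1ccc(OCc2ccccc2)cc1)O | intermediate
22 | aryne: 5,7-bis(benzyloxy)-2-[4-(benzyloxy)phenyl]-8-[4,6-bis(benzyloxy)-2,3-didehydrophenyl]-4H-chromen-4-one (triple bond between the future C8a and C4a) | O=c1cc(-c2ccc(OCc3ccccc3)cc2)oc2c(C3=C(OCc4ccccc4)C=C(OCc4ccccc4)C#C3)c(OCc3ccccc3)cc(OCc3ccccc3)c12 | intermediate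
23 | methyl (3S)-3-[4-(benzyloxy)phenyl]-3-(aryloxy)propanoate, aryl = 3,5-bis(benzyloxy)-2-(flavon-8-yl)phenyl potassiated at the position ortho to the ether oxygen (future C4a) | COC(=O)C[C@@H](c1ccc(OCc2ccccc2)cc1)Oc1c(-c2c(OCc3ccccc3)cc(OCc3ccccc3)c3c(=O)cc(-c4ccc(OCc5ccccc5)cc4)oc23)c(OCc2ccccc2)cc(OCc2ccccc2)c1[K] | intermediate
24 | (2S)-5,7-bis(benzyloxy)-2-[4-(benzyloxy)phenyl]-8-{5,7-bis(benzyloxy)-2-[4-(benzyloxy)phenyl]-4-oxo-4H-chromen-8-yl}-2,3-dihydro-4H-chromen-4-one | O=C1C[C@@H](c2ccc(OCc3ccccc3)cc2)Oc2c1c(OCc1ccccc1)cc(OCc1ccccc1)c2-c1c(OCc2ccccc2)cc(OCc2ccccc2)c2c(=O)cc(-c3ccc(OCc4ccccc4)cc3)oc12 | intermediate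
25 | (2S)-5,7-dihydroxy-8-[5,7-dihydroxy-2-(4-hydroxyphenyl)-4-oxo-4H-chromen-8-yl]-2-(4-hydroxyphenyl)-2,3-dihydro-4H-chromen-4-one | O=C1C[C@@H](c2ccc(O)cc2)Oc2c1c(O)cc(O)c2-c1c(O)cc(O)c2c(=O)cc(-c3ccc(O)cc3)oc12 | target

**Summary**
Total step count: 11. Longest linear sequence: 7 steps (1 → 2 → 4 → 5 → 16 → 18 → 24 → 25, steps 1, 2, 3, 6, 7, 10, 11).

**Steps most likely to fail**

Step 10 (bears the proposed method). What may go wrong: protonation of the aryl anion before it acylates, addition of the alkoxide at the wrong aryne terminus because of the neighbouring biaryl, capture of the aryne by the neighbouring 7''-benzyloxy oxygen, or base-induced retro-oxa-Michael opening that erodes C2. The fallback uses known chemistry, sets out from 16 and comes back at 24. Ipso-acylation of the aryl–silicon bond (AcCl, SnCl4, CH2Cl2, −78 °C; Friedel–Crafts acyldesilylation) should give the acetyl carbamate F1. Cleavage of the carbamate with DBU/Et2NH should give the 2-hydroxyacetophenone F2. Condensation with N,N-dimethylformamide dimethyl acetal should give the enaminone F3, and acid-induced cyclisation (aq. HCl, CH2Cl2) should give the 2-unsubstituted chromone F4. A rhodium-catalysed asymmetric 1,4-addition of 4-(benzyloxy)phenylboronic acid ([Rh(OH)(cod)]2 with the MeO-F12-BIPHEP enantiomer that leads to the (2S) product, toluene–water) should then give 24. The 2-aryl-substituted flavone half is inert to this addition, and C2 is set by the catalyst.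

Step 6. What may go wrong: slow transmetalation and reductive elimination at the tetra-ortho-substituted axis, so that protodezincation of 14 and reduction of 5 take over. The fallback sets out from 11 and 5 and comes back at 16, with the roles of the partners exchanged and boron in place of zinc. Lithiation of 11 by way of 12 and 13 as in step 6, followed by an iodine quench, should give the N-silyl aryl iodide F5, which the aqueous NaHSO4 work-up should convert into the aryl iodide F6. Miyaura borylation of 5 (B2pin2, PdCl2(dppf), KOAc, dioxane, 90 °C) should give the flavone 8-boronic ester F7. Suzuki–Miyaura coupling of F6 and F7 (Pd(OAc)2, SPhos, K3PO4, toluene–water, 100 °C) should give 16. Any N–H carbamate cleaved by the base during this coupling would appear as the phenol 17, which step 7 passes through in any case.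

Step 11. What may go wrong: over-reduction of the flavone C2''=C3'' bond or of the ketone, or hydrogenolytic opening of the benzylic C2–O1 bond before the sixth benzyl group has left. The fallback sets out from 24 and comes back at 25. It replaces reduction by Lewis-acid debenzylation with BCl3 and pentamethylbenzene as cation scavenger (CH2Cl2, −78 °C), which transfers the benzyl groups to the scavenger and makes no new compound (entry F0).

**Further compounds**
F1 | step 10 | 2-acetyl-3,5-bis(benzyloxy)-6-{5,7-bis(benzyloxy)-2-[4-(benzyloxy)phenyl]-4-oxo-4H-chromen-8-yl}phenyl N-(propan-2-yl)carbamate (acetyl in place of the silyl group of 16) | CC(C)NC(=O)Oc1c(-c2c(OCc3ccccc3)cc(OCc3ccccc3)c3c(=O)cc(-c4ccc(OCc5ccccc5)cc4)oc23)c(OCc2ccccc2)cc(OCc2ccccc2)c1C(C)=O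
F2 | step 10 | 8-[3-acetyl-4,6-bis(benzyloxy)-2-hydroxyphenyl]-5,7-bis(benzyloxy)-2-[4-(benzyloxy)phenyl]-4H-chromen-4-one | CC(=O)c1c(O)c(-c2c(OCc3ccccc3)cc(OCc3ccccc3)c3c(=O)cc(-c4ccc(OCc5ccccc5)cc4)oc23)c(OCc2ccccc2)cc1OCc1ccccc1
F3 | step 10 | (E)-3-(dimethylamino)prop-2-enoyl analogue of F2 (enaminone) | CN(C)/C=C/C(=O)c1c(O)c(-c2c(OCc3ccccc3)cc(OCc3ccccc3)c3c(=O)cc(-c4ccc(OCc5ccccc5)cc4)oc23)c(OCc2ccccc2)cc1OCc1ccccc1
F4 | step 10 | 5,7-bis(benzyloxy)-8-{5,7-bis(benzyloxy)-2-[4-(benzyloxy)phenyl]-4-oxo-4H-chromen-8-yl}-4H-chromen-4-one | O=c1ccoc2c1c(OCc1ccccc1)cc(OCc1ccccc1)c2-c1c(OCc2ccccc2)cc(OCc2ccccc2)c2c(=O)cc(-c3ccc(OCc4ccccc4)cc3)oc12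
F5 | step 6 | 3,5-bis(benzyloxy)-2-iodo-6-(trimethylsilyl)phenyl N-[tert-butyl(dimethyl)silyl]-N-(propan-2-yl)carbamate | CC(C)N([Si](C)(C)C(C)(C)C)C(=O)Oc1c(I)c(OCc2ccccc2)cc(OCc2ccccc2)c1[Si](C)(C)C
F6 | step 6 | 3,5-bis(benzyloxy)-2-iodo-6-(trimethylsilyl)phenyl N-(propan-2-yl)carbamate | CC(C)NC(=O)Oc1c(I)c(OCc2ccccc2)cc(OCc2ccccc2)c1[Si](C)(C)C
F7 | step 6 | 5,7-bis(benzyloxy)-2-[4-(benzyloxy)phenyl]-8-(4,4,5,5-tetramethyl-1,3,2-dioxaborolan-2-yl)-4H-chromen-4-one | CC1(C)OB(c2c(OCc3ccccc3)cc(OCc3ccccc3)c3c(=O)cc(-c4ccc(OCc5ccccc5)cc4)oc23)OC1(C)C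
F0 | step 11 | none | none
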